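**Retrosynthetic overview**
- Vitedoin A ← acid unmasking (2 MOM ethers, dimethyl acetal) ← ester reduction ← syn-dehydration of a tertiary aldol to give C1=C2.
- The carbocycle (C2–C3 bond) and the C4–aryl bond are made in one step: a Rh(I)/BINAP arylative aldol cyclization of enoate/α-keto acetal 10 with arylboronic acid 14, which sets C4 and C3.
- 10 ← Pd-catalysed coupling of bromo-cinnamate 7 with silyl enol ether 9; 7 ← catechol (mono-MOM, ortho-formylation, O-methylation, bromination, Doebner olefination).
- 14 ← catechol (mono-methylation, para-bromination, MOM protection, borylation).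
- Both benzene rings come intact from catechol; the only ring constructed is the dihydronaphthalene carbocycle (step 12).

Assumption: atom labels C1–C8a follow the target's naphthaldehyde numbering (C2 bears CHO, C3 bears CH2OH, C4 bears the aryl group, C5 = OMe, C6 = OH).
Assumption: (R)-BINAP is taken to deliver the aryl group to the C4 re face, as it does for β-aryl (E)-enones; if the first run gives the antipode, (S)-BINAP is used.

**Route**

Step 1
Reactants: 1 catechol
Product: 2 2-(methoxymethoxy)phenol
Conditions: NaH (1.0 equiv), MOMCl (1.0 equiv), THF/DMF, 0 °C → rt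
Reagents that add atoms: chloromethyl methyl ether, COCCl
Why: Statistical mono-O-alkylation of the monophenoxide (Williamson-type), with bis-ether and catechol separable and recyclable.

Step 2
Reactants: 2 2-(methoxymethoxy)phenol
Product: 3 2-hydroxy-3-(methoxymethoxy)benzaldehyde
Conditions: MgCl2, Et3N, (CH2O)n, MeCN, reflux
Reagents that add atoms: paraformaldehyde, C=O
Why: Magnesium-phenoxide-directed ortho-formylation (Casnati–Skattebøl) puts CHO on the only free ortho position of the phenol, and the MOM ether tolerates the basic, weakly Lewis-acidic medium.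

Step 3
Reactants: 3 2-hydroxy-3-(methoxymethoxy)benzaldehyde
Product: 4 2-methoxy-3-(methoxymethoxy)benzaldehyde
Conditions: MeI, K2CO3, DMF, 40 °C
Reagents that add atoms: iodomethane, CI
Why: Williamson O-methylation of the single free phenol fixes the future C5–OMe next to the formyl carbon (future C4).

Step 4
Reactants: 4 2-methoxy-3-(methoxymethoxy)benzaldehyde
Product: 5 6-bromo-2-methoxy-3-(methoxymethoxy)benzaldehyde
Conditions: NBS, DMF, rt, dark
Reagents that add atoms: N-bromosuccinimide, O=C1CCC(=O)N1Br
Why: Electrophilic aromatic bromination goes para to the 3-alkoxy group (the flanked 2-OMe is twisted out of conjugation), as is known for 2,3-dialkoxybenzaldehydes, giving the future C8a handle.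

Step 5
Reactants: 5 6-bromo-2-methoxy-3-(methoxymethoxy)benzaldehyde; 6 monomethyl malonate
Product: 7 methyl (E)-3-[6-bromo-2-methoxy-3-(methoxymethoxy)phenyl]prop-2-enoate
Conditions: pyridine, piperidine (cat.), 95 °C
Reagents that add atoms: none
Why: Knoevenagel–Doebner condensation with decarboxylation of the malonate half-ester gives the (E)-enoate (C4=C3–CO2Me) under conditions that leave MOM and ArBr untouched.

Step 6
Reactants: 8 1,1-dimethoxypropan-2-one
Product: 9 [(3,3-dimethoxyprop-1-en-2-yl)oxy]trimethylsilane
Conditions: LDA, THF, −78 °C; TMSCl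
Reagents that add atoms: chlorotrimethylsilane, C[Si](C)(C)Cl
Why: Kinetic deprotonation occurs at the unhindered methyl group, not the dialkoxy methine, and O-silylation gives a regiodefined enolate equivalent.

Step 7
Reactants: 7 methyl (E)-3-[6-bromo-2-methoxy-3-(methoxymethoxy)phenyl]prop-2-enoate; 9 silyl enol ether
Product: 10 methyl (E)-3-[6-(3,3-dimethoxy-2-oxopropyl)-2-methoxy-3-(methoxymethoxy)phenyl]prop-2-enoate
Conditions: Pd(OAc)2 (3 mol %), P(t-Bu)3 (6 mol %), Bu3SnF, CsF, toluene, 85 °C
Reagents that add atoms: none
Why: Pd-catalysed α-arylation of a silyl enol ether via an in situ tin enolate forms the C8a–C1 bond without strong base, so the enoate, MOM ether and acetal survive.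

Step 8
Reactants: 1 catechol
Product: 11 2-methoxyphenol (guaiacol)
Conditions: MeI (1.0 equiv), K2CO3, acetone, reflux
Reagents that add atoms: iodomethane, CI
Why: Statistical Williamson mono-methylation, with veratrole and catechol easily removed.

Step 9
Reactants: 11 2-methoxyphenol
Product: 12 4-bromo-2-methoxyphenol
Conditions: NBS, MeCN, 0 °C
Reagents that add atoms: N-bromosuccinimide, O=C1CCC(=O)N1Br
Why: Electrophilic aromatic bromination is directed para to the free OH, the stronger donor.

Step 10
Reactants: 12 4-bromo-2-methoxyphenol
Product: 13 4-bromo-2-methoxy-1-(methoxymethoxy)benzene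
Conditions: MOMCl, i-Pr2NEt, CH2Cl2, 0 °C → rt
Reagents that add atoms: chloromethyl methyl ether, COCCl
Why: Standard MOM protection of the phenol so it survives lithiation and comes off in the final acid step.

Step 11
Reactants: 13 4-bromo-2-methoxy-1-(methoxymethoxy)benzene
Product: 14 [3-methoxy-4-(methoxymethoxy)phenyl]boronic acid
Conditions: n-BuLi, THF, −78 °C; B(OiPr)3; aq NH4Cl
Reagents that add atoms: triisopropyl borate, CC(C)OB(OC(C)C)OC(C)C; water, O
Why: Br/Li exchange at −78 °C outpaces ortho-lithiation, and borate quench with mild hydrolysis gives the boronic acid with MOM intact.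

Step 12
Reactants: 10 enoate/α-keto acetal; 14 arylboronic acid
Product: 15 methyl (1S,2R,3S)-3-(dimethoxymethyl)-3-hydroxy-8-methoxy-7-(methoxymethoxy)-1-[3-methoxy-4-(methoxymethoxy)phenyl]-1,2,3,4-tetrahydronaphthalene-2-carboxylate
Conditions: [Rh(OH)((R)-BINAP)]2 (3 mol %), 14 (2 equiv), H2O (5 equiv), dioxane, 60 °C
Reagents that add atoms: none
Why: Proposed new method: aryl–Rh(I) from transmetalation of 14 adds enantioselectively to the (E)-enoate (ligand-controlled face, sets C4 as S), and the resulting Rh oxa-π-allyl ester enolate is trapped intramolecularly by the activated α-keto acetal before protonation, closing the six-membered ring through C2–C3; a chair-like chelated transition state with C4–H in the enolate plane (A(1,3) strain) forces closure anti to the new aryl group, giving the trans C3/C4 relationship and OH cis to CO2Me; the closest known reaction type is the Rh/BINAP conjugate addition–aldol cyclization of arylboronic acids with enone-ketones (itself built on the Hayashi–Miyaura addition), here extended to an ester enolate, a di-ortho-substituted cinnamate and a benzo-fused tether.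

Step 13
Reactants: 15 tertiary aldol
Product: 16 methyl (1S,2R)-3-(dimethoxymethyl)-8-methoxy-7-(methoxymethoxy)-1-[3-methoxy-4-(methoxymethoxy)phenyl]-1,2-dihydronaphthalene-2-carboxylate
Conditions: Burgess reagent, toluene, 70 °C
Reagents that add atoms: none
Why: Burgess syn-elimination (Ei) can only use a hydrogen cis to the OH, and since the C3–H is trans to it, the benzylic C1–H is removed to give the aryl-conjugated C1=C2 alkene without touching C3 or C4.

Step 14
Reactants: 16 dihydronaphthalene ester
Product: 17 [(1S,2R)-3-(dimethoxymethyl)-8-methoxy-7-(methoxymethoxy)-1-[3-methoxy-4-(methoxymethoxy)phenyl]-1,2-dihydronaphthalen-2-yl]methanol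
Conditions: DIBAL-H (2.5 equiv), CH2Cl2, −78 °C; Rochelle salt
Reagents that add atoms: none
Why: Low-temperature hydride reduction of the ester to the primary alcohol leaves the acetal, MOM ethers and alkene intact and avoids base-mediated epimerization at C3.

Step 15
Reactants: 17 protected alcohol
Product: 18 vitedoin A, (3R,4S)-6-hydroxy-4-(4-hydroxy-3-methoxyphenyl)-3-(hydroxymethyl)-5-methoxy-3,4-dihydronaphthalene-2-carbaldehyde
Conditions: 2 M HCl, THF/H2O, 40 °C, degassed
Reagents that add atoms: water, O
Why: Acid hydrolysis cleaves both aryl MOM ethers and converts the allylic dimethyl acetal into the conjugated aldehyde in one operation, with neither stereocentre acidic under these conditions.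

**Compound list**
1 | catechol | Oc1ccccc1O | starting material
2 | 2-(methoxymethoxy)phenol | COCOc1ccccc1O | intermediate
3 | 2-hydroxy-3-(methoxymethoxy)benzaldehyde | COCOc1cccc(C=O)c1O | intermediate
4 | 2-methoxy-3-(methoxymethoxy)benzaldehyde | COCOc1cccc(C=O)c1OC | intermediate
5 | 6-bromo-2-methoxy-3-(methoxymethoxy)benzaldehyde | COCOc1ccc(Br)c(C=O)c1OC | intermediate
6 | monomethyl malonate (3-methoxy-3-oxopropanoic acid) | COC(=O)CC(=O)O | starting material
7 | methyl (E)-3-[6-bromo-2-methoxy-3-(methoxymethoxy)phenyl]prop-2-enoate | COC(=O)/C=C/c1c(Br)ccc(OCOC)c1OC | intermediate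
8 | 1,1-dimethoxypropan-2-one | CC(=O)C(OC)OC | starting material
9 | [(3,3-dimethoxyprop-1-en-2-yl)oxy]trimethylsilane | C=C(O[Si](C)(C)C)C(OC)OC | intermediate
10 | methyl (E)-3-[6-(3,3-dimethoxy-2-oxopropyl)-2-methoxy-3-(methoxymethoxy)phenyl]prop-2-enoate | COC(=O)/C=C/c1c(CC(=O)C(OC)OC)ccc(OCOC)c1OC | intermediate
11 | 2-methoxyphenol | COc1ccccc1O | intermediate
12 | 4-bromo-2-methoxyphenol | COc1cc(Br)ccc1O | intermediate
13 | 4-bromo-2-methoxy-1-(methoxymethoxy)benzene | COCOc1ccc(Br)cc1OC | intermediate
14 | [3-methoxy-4-(methoxymethoxy)phenyl]boronic acid | COCOc1ccc(B(O)O)cc1OC | intermediate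
15 | methyl (1S,2R,3S)-3-(dimethoxymethyl)-3-hydroxy-8-methoxy-7-(methoxymethoxy)-1-[3-methoxy-4-(methoxymethoxy)phenyl]-1,2,3,4-tetrahydronaphthalene-2-carboxylate | COc1cc([C@H]2c3c(ccc(OCOC)c3OC)C[C@@](O)(C(OC)OC)[C@@H]2C(=O)OC)ccc1OCOC | intermediate
16 | methyl (1S,2R)-3-(dimethoxymethyl)-8-methoxy-7-(methoxymethoxy)-1-[3-methoxy-4-(methoxymethoxy)phenyl]-1,2-dihydronaphthalene-2-carboxylate | COc1cc([C@H]2c3c(ccc(OCOC)c3OC)C=C(C(OC)OC)[C@@H]2C(=O)OC)ccc1OCOC | intermediate
17 | [(1S,2R)-3-(dimethoxymethyl)-8-methoxy-7-(methoxymethoxy)-1-[3-methoxy-4-(methoxymethoxy)phenyl]-1,2-dihydronaphthalen-2-yl]methanol | COc1cc([C@H]2c3c(ccc(OCOC)c3OC)C=C(C(OC)OC)[C@@H]2CO)ccc1OCOC | intermediate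
18 | vitedoin A, (3R,4S)-6-hydroxy-4-(4-hydroxy-3-methoxyphenyl)-3-(hydroxymethyl)-5-methoxy-3,4-dihydronaphthalene-2-carbaldehyde | COc1cc([C@H]2c3c(ccc(O)c3OC)C=C(C=O)[C@@H]2CO)ccc1O | target

**Step count**
Total steps: 15. Longest linear sequence: 10 (steps 1, 2, 3, 4, 5, 7, 12, 13, 14, 15).

**Steps most likely to fail, with fallbacks**
1. Step 12 (proposed new Rh arylative aldol cyclization). The ester-derived Rh enolate may be protonated before it cyclizes, or the hindered cinnamate may react slowly. Fallback with known chemistry: decouple the events.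
   - Run a standard Rh/(R)-BINAP Hayashi–Miyaura 1,4-addition of 14 to bromo-cinnamate 7 to set C4.
   - Allylate the ester enolate at C3 (LDA, allyl bromide), then Suzuki-vinylate the aryl bromide.
   - Ozonolyse both alkenes to the dialdehyde and close the ring by amine-catalysed intramolecular aldol condensation (C1=C2).
   - Equilibrate C3 to trans with DBU, reduce with DIBAL, oxidise the allylic alcohol selectively with MnO2, and remove MOM with acid.
2. Step 13 (regiochemistry of dehydration). If the aldol diastereomer has OH trans to the ester, elimination toward the acidic C3–H would give the C2=C3 isomer and destroy C3. Fallback: reduce the ester of 15 first (LiBH4) and protect the primary alcohol as its TBS ether, so C3–H is no longer activated and only the aryl-conjugated C1=C2 alkene is favoured on dehydration (SOCl2/pyridine or Martin sulfurane); the final acid step also removes TBS.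
3. Step 7 (Pd coupling at a hindered aryl bromide next to the enoate). Fallback: build the side chain by polar chemistry before the olefination.
   - Protect aldehyde 5 as its dimethyl acetal and carry out Br/Li exchange.
   - Open 2-(dimethoxymethyl)oxirane with the aryllithium (BF3·OEt2) and oxidise the secondary alcohol with Dess–Martin periodinane to the α-keto acetal.
   - Selectively hydrolyse the more labile benzaldehyde acetal and apply the Doebner olefination of step 5 to reach 10.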